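**Retrosynthetic overview**

1. Numbering: chain C1 (bears ring A and ring C), C2 (CH3), C3 (CH3), C4 (CH2 to ring D); ring A is the acylphloroglucinol, ring B the 4-methoxyphenyl ring; the target is (1R,2R,3S). The five benzyl ethers come off last, and before that the ring A–acyl bond is made by Friedel–Crafts acylation of a symmetric tribenzyloxy ring A.
2. C3 is set by iridium-catalysed hydrogenation of a geometrically pure (E)-C3=C4 alkene. The alkene comes from the (Z)-enol triflate of a benzyl ketone (C3–CH3 by Negishi coupling), and the ketone from a Weinreb amide and the ring D benzyl Grignard reagent (C3–C4).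
3. The strategy rests on the phenol oxygen of ring A that sits ortho to C1: that oxygen, two ring A carbons, C1, C2 and C3 as a carbonyl form a six-membered lactone (a trans-3-methyl-4-aryl-dihydrocoumarin). It is the only ring made in the route and is opened again to the Weinreb amide.
4. The lactone is cut at C1–C2 and at the aryl O–C3(=O) bond: ring A ortho-quinone methide plus the azolium enolate of a propanoyl donor under a chiral N-heterocyclic carbene.
5. The quinone methide precursor is a sulfone made from 2,4,6-trihydroxybenzaldehyde by dibenzylation, addition of the ring C Grignard reagent and exchange of the benzhydrol OH for p-toluenesulfinate.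

Key step: step 4

Assumption: N-propanoylimidazole is bought, and the absolute sense of the triazolium catalyst (step 4) and of the iridium catalyst (step 10) is fixed on a small run, both enantiomers of each being available; the route is written for the enantiomers that give 4R and 3S.
Remark: the descriptor at C2 is S while C3 is a carbonyl or alkene carbon and becomes R in 18 with no change of geometry, because the CIP ranking of C1 and C3 is exchanged.

**Route**

Step 1
Reactants: 1 2,4,6-trihydroxybenzaldehyde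
Product: 2 2,4-bis(benzyloxy)-6-hydroxybenzaldehyde
Conditions: BnBr (2.05 equiv), K2CO3 (2.2 equiv), DMF, 0 °C to rt
Reagents that add atoms: benzyl bromide, BrCc1ccccc1
Why: Williamson etherification in which the 4-OH and one 2-OH are alkylated, while the last ortho OH, hydrogen-bonded to the aldehyde, should stay free with a weak base and two equivalents of halide.

Step 2
Reactants: 2 2,4-bis(benzyloxy)-6-hydroxybenzaldehyde; 3 1-benzyloxy-4-bromobenzene
Product: 5 rac-3,5-bis(benzyloxy)-2-{[4-(benzyloxy)phenyl](hydroxy)methyl}phenol, via 4-(benzyloxy)phenylmagnesium bromide 4 (not isolated)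
Conditions: 3 (2.5 equiv), Mg, THF, reflux; then 2, THF, 0 °C to rt; aq NH4Cl; crude product used at once
Reagents that add atoms: none
Why: Grignard addition to a salicylaldehyde, in which the first equivalent is consumed by the phenol and the second adds to the aldehyde of the magnesium phenoxide; the new stereocentre is racemic and is erased in step 4.

Step 3
Reactants: 5 rac-3,5-bis(benzyloxy)-2-{[4-(benzyloxy)phenyl](hydroxy)methyl}phenol
Product: 6 rac-3,5-bis(benzyloxy)-2-{[4-(benzyloxy)phenyl](4-methylbenzenesulfonyl)methyl}phenol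
Conditions: p-TolSO2H (1.5 equiv), CH2Cl2, rt
Reagents that add atoms: p-toluenesulfinic acid, Cc1ccc(cc1)S(=O)O
Why: SN1-type substitution in which the sulfinic acid ionises the electron-rich ortho-hydroxybenzhydrol and the sulfinate captures the cation at sulfur, giving a storable quinone methide precursor.

Step 4
Reactants: 6 rac-3,5-bis(benzyloxy)-2-{[4-(benzyloxy)phenyl](4-methylbenzenesulfonyl)methyl}phenol; 7 N-propanoylimidazole
Product: 10 (3S,4R)-5,7-bis(benzyloxy)-4-[4-(benzyloxy)phenyl]-3-methylchroman-2-one (trans lactone), via ortho-quinone methide 8 (not isolated), via cis lactone 9 (not isolated)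
Conditions: 7 (2 equiv), (5aS,10bR)-2-mesityl-5a,10b-dihydro-4H,6H-indeno[2,1-b][1,2,4]triazolo[4,3-d][1,4]oxazin-2-ium tetrafluoroborate (15 mol %), Cs2CO3 (1.5 equiv), 4 Å MS, THF, 0 °C to rt, 6 added slowly; then DBU (0.5 equiv), rt
Reagents that add atoms: none
Why: Cs2CO3 deprotonates the phenol of 6 and expels sulfinate to give quinone methide 8, while the carbene is acylated by 7 and deprotonated to the azolium enolate, whose C2 adds to the methide carbon C1; the phenoxide so regenerated then acylates on the acyl azolium and frees the carbene. The closest known reaction type is the carbene-catalysed formal [4+2] annulation of azolium enolates with ortho-quinone methides to 3,4-dihydrocoumarins. The single six-membered lactone ring is closed by 6-exo-trig O-acylation after the C1–C2 bond has formed. C1 (lactone C4, R) is set by the aminoindanol backbone of the catalyst, which shields one face of the bound enolate. C2 (lactone C3) is expected to form cis (9) and is then moved by DBU to the trans isomer 10, in which the methyl group lies anti to the C4 aryl group that the C5 benzyloxy group holds pseudoaxial. The step needs enantioface control at C1 and annulation in preference to self-condensation of 8; the two benzyloxy donors on ring A stabilise 8, slow addition keeps its concentration low, and rearomatisation of ring A drives the addition.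

Step 5
Reactants: 10 (3S,4R)-5,7-bis(benzyloxy)-4-[4-(benzyloxy)phenyl]-3-methylchroman-2-one
Product: 11 (2S,3R)-3-[2,4-bis(benzyloxy)-6-hydroxyphenyl]-3-[4-(benzyloxy)phenyl]-N-methoxy-N,2-dimethylpropanamide
Conditions: MeNH(OMe)·HCl (3 equiv), AlMe3 (3 equiv), CH2Cl2, 0 °C to rt
Reagents that add atoms: N,O-dimethylhydroxylamine hydrochloride, CNOC.Cl
Why: Weinreb aminolysis of an aryl lactone with the aluminium amide, which should open the activated aryl ester at low temperature without touching the C2 stereocentre.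

Step 6
Reactants: 11 (2S,3R)-3-[2,4-bis(benzyloxy)-6-hydroxyphenyl]-3-[4-(benzyloxy)phenyl]-N-methoxy-N,2-dimethylpropanamide
Product: 12 (2S,3R)-3-[4-(benzyloxy)phenyl]-N-methoxy-N,2-dimethyl-3-[2,4,6-tris(benzyloxy)phenyl]propanamide
Conditions: BnBr (1.3 equiv), K2CO3 (2 equiv), DMF, rt
Reagents that add atoms: benzyl bromide, BrCc1ccccc1
Why: Williamson etherification that blocks the phenol (which would otherwise close a chromanol hemiketal on the later C3 ketone) and makes ring A symmetric, so that step 11 can give only one regioisomer.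

Step 7
Reactants: 12 (2S,3R)-3-[4-(benzyloxy)phenyl]-N-methoxy-N,2-dimethyl-3-[2,4,6-tris(benzyloxy)phenyl]propanamide; 13 4-benzyloxybenzyl chloride
Product: 15 (3S,4R)-1,4-bis[4-(benzyloxy)phenyl]-3-methyl-4-[2,4,6-tris(benzyloxy)phenyl]butan-2-one, via 4-(benzyloxy)benzylmagnesium chloride 14 (not isolated)
Conditions: 13 (3 equiv), Mg, Et2O, 0 °C; then 12, THF, 0 °C to rt; aq NH4Cl
Reagents that add atoms: none
Why: Weinreb ketone synthesis, in which the chelated tetrahedral intermediate survives until work-up, so the benzyl Grignard reagent adds once and brings in C4 and ring D.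

Step 8
Reactants: 15 (3S,4R)-1,4-bis[4-(benzyloxy)phenyl]-3-methyl-4-[2,4,6-tris(benzyloxy)phenyl]butan-2-one
Product: 16 (1Z,3S,4R)-1,4-bis[4-(benzyloxy)phenyl]-3-methyl-4-[2,4,6-tris(benzyloxy)phenyl]but-1-en-2-yl trifluoromethanesulfonate
Conditions: KN(SiMe3)2 (1.3 equiv), THF, −78 °C, ketone added to base; PhNTf2 (1.4 equiv), −78 to 0 °C
Reagents that add atoms: N-phenylbis(trifluoromethanesulfonimide), O=S(=O)(N(c1ccccc1)S(=O)(=O)C(F)(F)F)C(F)(F)F
Why: Regioselective enolate O-triflation: the base removes the far more acidic and less hindered benzylic C4–H and not the tertiary C2–H, and the enolate should form with ring D syn to oxygen and away from the bulky C2 substituent, which fixes the Z geometry and leaves C2 untouched.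

Step 9
Reactants: 16 (1Z,3S,4R)-1,4-bis[4-(benzyloxy)phenyl]-3-methyl-4-[2,4,6-tris(benzyloxy)phenyl]but-1-en-2-yl trifluoromethanesulfonate
Product: 17 (1E,3S,4R)-1,4-bis[4-(benzyloxy)phenyl]-2,3-dimethyl-4-[2,4,6-tris(benzyloxy)phenyl]but-1-ene
Conditions: Zn(CH3)2 (2 equiv), Pd(PPh3)4 (5 mol %), THF, 0 to 50 °C
Reagents that add atoms: dimethylzinc, C[Zn]C
Why: Negishi cross-coupling of an alkenyl triflate, which proceeds with retention of alkene geometry and should therefore place the new C3 methyl group cis to ring D (E alkene).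

Step 10
Reactants: 17 (1E,3S,4R)-1,4-bis[4-(benzyloxy)phenyl]-2,3-dimethyl-4-[2,4,6-tris(benzyloxy)phenyl]but-1-ene
Product: 18 1,3,5-tris(benzyloxy)-2-{(1R,2R,3S)-1,4-bis[4-(benzyloxy)phenyl]-2,3-dimethylbutyl}benzene
Conditions: [Ir(cod)(L)][B(3,5-(CF3)2C6H3)4] (2 mol %; L = 4-tert-butyl-2-[2-(diphenylphosphanyl)phenyl]-4,5-dihydrooxazole, enantiomer giving (3S)-18), H2 (50 bar), CH2Cl2, rt
Reagents that add atoms: none
Why: Iridium/P,N-ligand asymmetric hydrogenation of an unfunctionalised trisubstituted alkene, in which the catalyst selects the face of the geometrically pure E alkene and should set C3 as S, while the homogeneous cationic catalyst leaves the benzyl ethers intact.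

Step 11
Reactants: 18 1,3,5-tris(benzyloxy)-2-{(1R,2R,3S)-1,4-bis[4-(benzyloxy)phenyl]-2,3-dimethylbutyl}benzene; 19 3-(4-methoxyphenyl)propanoic acid
Product: 21 1-(2,4,6-tris(benzyloxy)-3-{(1R,2R,3S)-1,4-bis[4-(benzyloxy)phenyl]-2,3-dimethylbutyl}phenyl)-3-(4-methoxyphenyl)propan-1-one, via mixed trifluoroacetic anhydride 20 (not isolated)
Conditions: 19 (1.5 equiv), (CF3CO)2O (2 equiv), CH2Cl2, 0 °C; then 18, 0 °C to rt
Reagents that add atoms: none
Why: Friedel–Crafts acylation through the mixed anhydride, which needs no metal Lewis acid; the trialkoxy ring A is far more nucleophilic than rings C and D, and its two free positions are equivalent.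

Step 12
Reactants: 21 1-(2,4,6-tris(benzyloxy)-3-{(1R,2R,3S)-1,4-bis[4-(benzyloxy)phenyl]-2,3-dimethylbutyl}phenyl)-3-(4-methoxyphenyl)propan-1-one
Product: 22 1-(2,4,6-trihydroxy-3-{(1R,2R,3S)-1,4-bis(4-hydroxyphenyl)-2,3-dimethylbutyl}phenyl)-3-(4-methoxyphenyl)propan-1-one (target)
Conditions: H2 (1 atm), Pd/C (10 %), EtOAc–MeOH, rt
Reagents that add atoms: none
Why: Catalytic hydrogenolysis of the five aryl benzyl ethers; the doubly ortho-hydroxylated, hydrogen-bonded aryl ketone should not be reduced at 1 atm, and none of the three stereocentres carries a cleavable bond.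

**Compound list**

1 | 2,4,6-trihydroxybenzaldehyde | O=Cc1c(O)cc(O)cc1O | starting material
2 | 2,4-bis(benzyloxy)-6-hydroxybenzaldehyde | O=Cc1c(O)cc(OCc2ccccc2)cc1OCc1ccccc1 | intermediate
3 | 1-benzyloxy-4-bromobenzene | Brc1ccc(OCc2ccccc2)cc1 | starting material
4 | 4-(benzyloxy)phenylmagnesium bromide | Br[Mg]c1ccc(OCc2ccccc2)cc1 | intermediate (not isolated)
5 | rac-3,5-bis(benzyloxy)-2-{[4-(benzyloxy)phenyl](hydroxy)methyl}phenol | OC(c1ccc(OCc2ccccc2)cc1)c1c(O)cc(OCc2ccccc2)cc1OCc1ccccc1 | intermediate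
6 | rac-3,5-bis(benzyloxy)-2-{[4-(benzyloxy)phenyl](4-methylbenzenesulfonyl)methyl}phenol | Cc1ccc(S(=O)(=O)C(c2ccc(OCc3ccccc3)cc2)c2c(O)cc(OCc3ccccc3)cc2OCc2ccccc2)cc1 | intermediate
7 | N-propanoylimidazole | CCC(=O)n1ccnc1 | starting material
8 | 3,5-bis(benzyloxy)-6-[4-(benzyloxy)benzylidene]cyclohexa-2,4-dien-1-one (ortho-quinone methide; geometry of the exocyclic alkene not fixed) | O=C1C=C(OCc2ccccc2)C=C(OCc2ccccc2)C1=Cc1ccc(OCc2ccccc2)cc1 | intermediate (not isolated)
9 | (3R,4R)-5,7-bis(benzyloxy)-4-[4-(benzyloxy)phenyl]-3-methylchroman-2-one (cis lactone) | O=C1Oc2cc(OCc3ccccc3)cc(OCc3ccccc3)c2[C@@H](c2ccc(OCc3ccccc3)cc2)[C@H]1C | intermediate (not isolated)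
10 | (3S,4R)-5,7-bis(benzyloxy)-4-[4-(benzyloxy)phenyl]-3-methylchroman-2-one (trans lactone) | O=C1Oc2cc(OCc3ccccc3)cc(OCc3ccccc3)c2[C@@H](c2ccc(OCc3ccccc3)cc2)[C@@H]1C | intermediate
11 | (2S,3R)-3-[2,4-bis(benzyloxy)-6-hydroxyphenyl]-3-[4-(benzyloxy)phenyl]-N-methoxy-N,2-dimethylpropanamide | CON(C)C(=O)[C@@H](C)[C@H](c1ccc(OCc2ccccc2)cc1)c1c(O)cc(OCc2ccccc2)cc1OCc1ccccc1 | intermediate
12 | (2S,3R)-3-[4-(benzyloxy)phenyl]-N-methoxy-N,2-dimethyl-3-[2,4,6-tris(benzyloxy)phenyl]propanamide | CON(C)C(=O)[C@@H](C)[C@H](c1ccc(OCc2ccccc2)cc1)c1c(OCc2ccccc2)cc(OCc2ccccc2)cc1OCc1ccccc1 | intermediate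
13 | 4-benzyloxybenzyl chloride | ClCc1ccc(OCc2ccccc2)cc1 | starting material
14 | 4-(benzyloxy)benzylmagnesium chloride | Cl[Mg]Cc1ccc(OCc2ccccc2)cc1 | intermediate (not isolated)
15 | (3S,4R)-1,4-bis[4-(benzyloxy)phenyl]-3-methyl-4-[2,4,6-tris(benzyloxy)phenyl]butan-2-one | O=C(Cc1ccc(OCc2ccccc2)cc1)[C@@H](C)[C@H](c1ccc(OCc2ccccc2)cc1)c1c(OCc2ccccc2)cc(OCc2ccccc2)cc1OCc1ccccc1 | intermediate
16 | (1Z,3S,4R)-1,4-bis[4-(benzyloxy)phenyl]-3-methyl-4-[2,4,6-tris(benzyloxy)phenyl]but-1-en-2-yl trifluoromethanesulfonate | O=S(=O)(O/C(=C\c1ccc(OCc2ccccc2)cc1)[C@@H](C)[C@H](c1ccc(OCc2ccccc2)cc1)c1c(OCc2ccccc2)cc(OCc2ccccc2)cc1OCc1ccccc1)C(F)(F)F | intermediate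
17 | (1E,3S,4R)-1,4-bis[4-(benzyloxy)phenyl]-2,3-dimethyl-4-[2,4,6-tris(benzyloxy)phenyl]but-1-ene | C/C(=C\c1ccc(OCc2ccccc2)cc1)[C@@H](C)[C@H](c1ccc(OCc2ccccc2)cc1)c1c(OCc2ccccc2)cc(OCc2ccccc2)cc1OCc1ccccc1 | intermediate
18 | 1,3,5-tris(benzyloxy)-2-{(1R,2R,3S)-1,4-bis[4-(benzyloxy)phenyl]-2,3-dimethylbutyl}benzene | C(Oc1cc(OCc2ccccc2)c([C@@H](c2ccc(OCc3ccccc3)cc2)[C@H](C)[C@@H](C)Cc2ccc(OCc3ccccc3)cc2)c(OCc2ccccc2)c1)c1ccccc1 | intermediate
19 | 3-(4-methoxyphenyl)propanoic acid | COc1ccc(CCC(=O)O)cc1 | starting material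
20 | 3-(4-methoxyphenyl)propanoic trifluoroacetic anhydride | COc1ccc(CCC(=O)OC(=O)C(F)(F)F)cc1 | intermediate (not isolated)
21 | 1-(2,4,6-tris(benzyloxy)-3-{(1R,2R,3S)-1,4-bis[4-(benzyloxy)phenyl]-2,3-dimethylbutyl}phenyl)-3-(4-methoxyphenyl)propan-1-one | COc1ccc(CCC(=O)c2c(OCc3ccccc3)cc(OCc3ccccc3)c([C@@H](c3ccc(OCc4ccccc4)cc3)[C@H](C)[C@@H](C)Cc3ccc(OCc4ccccc4)cc3)c2OCc2ccccc2)cc1 | intermediate
22 | 1-(2,4,6-trihydroxy-3-{(1R,2R,3S)-1,4-bis(4-hydroxyphenyl)-2,3-dimethylbutyl}phenyl)-3-(4-methoxyphenyl)propan-1-one | COc1ccc(CCC(=O)c2c(O)cc(O)c([C@@H](c3ccc(O)cc3)[C@H](C)[C@@H](C)Cc3ccc(O)cc3)c2O)cc1 | target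

**Step count**

Total: 12 steps. Longest linear sequence: 12 steps (1 to 22); compounds 3, 7, 13 and 19 enter as bought materials.

**Steps most likely to fail**

Step 4. The quinone methide carries a benzyloxy group next to the methide carbon and its alkene geometry is not fixed, so facial selectivity at C1 may be poor. It may also oligomerise faster than the alkyl acyl azolium is enolised, and the cis-to-trans equilibration at C2 may stop short. The fallback builds the same lactone in another order, setting out from aldehyde 2. Heating 2 with Ph3P=CHCO2Et in N,N-diethylaniline should give, by Wittig olefination and lactonisation, 5,7-bis(benzyloxy)coumarin F1. Rhodium-catalysed asymmetric 1,4-addition of 4-(benzyloxy)phenylboronic acid ([Rh(acac)(C2H4)2], the SEGPHOS enantiomer that gives 4R, dioxane–water, 60 °C) should then give (R)-5,7-bis(benzyloxy)-4-[4-(benzyloxy)phenyl]chroman-2-one F2. Its lithium enolate (LiN(SiMe3)2, THF, −78 °C) is methylated with MeI on the face anti to the pseudoaxial C4 aryl group, which is kinetic trans control, and the route is rejoined at trans lactone 10.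

Step 10. The alkene is hindered by the branched C2 substituent, so conversion may stall, and the existing C2 centre may oppose the catalyst and lower the facial selectivity at C3. The fallback sets out from ketone 15 and relies on substrate control. Addition of Me3SiCH2MgCl in the presence of CeCl3 (THF, −78 °C) should give (3S,4R)-1,4-bis[4-(benzyloxy)phenyl]-3-methyl-4-[2,4,6-tris(benzyloxy)phenyl]-2-[(trimethylsilyl)methyl]butan-2-ol F3 as a mixture of carbinol epimers. Peterson elimination with KH in THF should give (3S,4R)-1,4-bis[4-(benzyloxy)phenyl]-3-methyl-2-methylidene-4-[2,4,6-tris(benzyloxy)phenyl]butane F4. F4 is hydrogenated with RhCl(PPh3)3 under H2 in benzene–ethanol. On the allylic-strain model the C2–H bond eclipses the methylidene group and hydrogen is delivered anti to the diarylmethyl group, which corresponds to 3S; whether this conformer is the reactive one is not certain. The route is rejoined at 18.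

Step 11. Trifluoroacetic acid may cleave or shift benzyl groups on the very electron-rich ring A, or ipso attack may split off the C1 substituent. The fallback sets out from 18 and avoids acid-mediated acylation. Vilsmeier–Haack formylation (POCl3, DMF, 0 °C to rt, aqueous NaOAc) should give 2,4,6-tris(benzyloxy)-3-{(1R,2R,3S)-1,4-bis[4-(benzyloxy)phenyl]-2,3-dimethylbutyl}benzaldehyde F5. Addition of 2-(4-methoxyphenyl)ethylmagnesium bromide (THF, 0 °C) should give 1-(2,4,6-tris(benzyloxy)-3-{(1R,2R,3S)-1,4-bis[4-(benzyloxy)phenyl]-2,3-dimethylbutyl}phenyl)-3-(4-methoxyphenyl)propan-1-ol F6 as a mixture of carbinol epimers. Oxidation with Dess–Martin periodinane (CH2Cl2, rt) rejoins the route at ketone 21.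

**Further compounds**

F1 | step 4 | 5,7-bis(benzyloxy)coumarin | O=C1C=Cc2c(OCc3ccccc3)cc(OCc3ccccc3)cc2O1
F2 | step 4 | (R)-5,7-bis(benzyloxy)-4-[4-(benzyloxy)phenyl]chroman-2-one | O=C1C[C@H](c2ccc(OCc3ccccc3)cc2)c2c(OCc3ccccc3)cc(OCc3ccccc3)cc2O1
F3 | step 10 | (3S,4R)-1,4-bis[4-(benzyloxy)phenyl]-3-methyl-4-[2,4,6-tris(benzyloxy)phenyl]-2-[(trimethylsilyl)methyl]butan-2-ol (C2 epimers) | C[Si](C)(C)CC(O)(Cc1ccc(OCc2ccccc2)cc1)[C@@H](C)[C@H](c1ccc(OCc2ccccc2)cc1)c1c(OCc2ccccc2)cc(OCc2ccccc2)cc1OCc1ccccc1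
F4 | step 10 | (3S,4R)-1,4-bis[4-(benzyloxy)phenyl]-3-methyl-2-methylidene-4-[2,4,6-tris(benzyloxy)phenyl]butane | C=C(Cc1ccc(OCc2ccccc2)cc1)[C@@H](C)[C@H](c1ccc(OCc2ccccc2)cc1)c1c(OCc2ccccc2)cc(OCc2ccccc2)cc1OCc1ccccc1
F5 | step 11 | 2,4,6-tris(benzyloxy)-3-{(1R,2R,3S)-1,4-bis[4-(benzyloxy)phenyl]-2,3-dimethylbutyl}benzaldehyde | O=Cc1c(OCc2ccccc2)cc(OCc2ccccc2)c([C@@H](c2ccc(OCc3ccccc3)cc2)[C@H](C)[C@@H](C)Cc2ccc(OCc3ccccc3)cc2)c1OCc1ccccc1
F6 | step 11 | 1-(2,4,6-tris(benzyloxy)-3-{(1R,2R,3S)-1,4-bis[4-(benzyloxy)phenyl]-2,3-dimethylbutyl}phenyl)-3-(4-methoxyphenyl)propan-1-ol (carbinol epimers) | COc1ccc(CCC(O)c2c(OCc3ccccc3)cc(OCc3ccccc3)c([C@@H](c3ccc(OCc4ccccc4)cc3)[C@H](C)[C@@H](C)Cc3ccc(OCc4ccccc4)cc3)c2OCc2ccccc2)cc1
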